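**Plan**
- Retrosynthesis: the methoxyquinone is opened to a 2,3,5-trimethoxyphenyl ring, the acetate to the secondary alcohol, and the C2–O bond to a C2–B bond.
- The side chain is then cut at two bonds at once, ring carbon–C1 and C2–C3, leaving an aryl bromide, a vinylboronic ester (C1 and C2) and an undecyl Grignard reagent (C3 to C13).
- Enabling feature: the acetoxy carbon C2 sits between the CH2 group (C1) bound to the six-membered ring and an unbranched undecyl chain, which is the imprint of a vinylboron unit inserted between an aryl electrophile and an alkyl nucleophile.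
- Forward: 5-bromovanillin is turned into the trimethoxy bromoarene, the chain is joined in one three-component coupling, and C–B oxidation, acetylation and oxidative demethylation finish the target; the only ring is the purchased benzene ring and no ring is formed.
- Stereochemistry: the single stereocenter (R at C2) is set in the coupling by a chiral ferrocenyl bisphosphine on palladium and is carried with retention through the C–B oxidation.

Key step: step 5

Assumption (remark on the chemistry): L is the Mandyphos-type ligand 1,1'-bis[bis(4-methoxy-3,5-dimethylphenyl)phosphino]-2,2'-bis[(dimethylamino)(phenyl)methyl]ferrocene; both antipodes are commercial, and the one that delivers the (R)-boronate is used, its sense being checked on the derived alcohol by Mosher ester analysis in a pilot run.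

**Route**

Step 1
Reactants: 1 5-bromovanillin (3-bromo-4-hydroxy-5-methoxybenzaldehyde)
Product: 2 3-bromo-4,5-dimethoxybenzaldehyde
Conditions: MeI, K2CO3, DMF, rt
Reagents that add atoms: iodomethane, CI
Why: Williamson ether synthesis, in which the phenoxide of 1, made acidic by the para formyl group and the ortho bromine, should be alkylated cleanly at oxygen by iodomethane.

Step 2
Reactants: 2 3-bromo-4,5-dimethoxybenzaldehyde
Product: 4 3-bromo-4,5-dimethoxyphenol, via aryl formate 3 (not isolated)
Conditions: mCPBA, CH2Cl2, 0 °C to rt; then K2CO3 (cat.), MeOH, rt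
Reagents that add atoms: 3-chloroperoxybenzoic acid (mCPBA), OOC(=O)c1cccc(Cl)c1
Why: Baeyer-Villiger oxidation, in which the electron-rich aryl group bearing a para methoxy group should migrate in preference to hydride to give formate 3, which base-catalysed transesterification with methanol then cleaves to the phenol.

Step 3
Reactants: 4 3-bromo-4,5-dimethoxyphenol
Product: 5 1-bromo-2,3,5-trimethoxybenzene
Conditions: MeI, K2CO3, acetone, reflux
Reagents that add atoms: iodomethane, CI
Why: Williamson ether synthesis on the phenoxide of 4, after which the ring carries next to bromine the 2,3,5-trimethoxy pattern that maps onto the methoxyquinone.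

Step 4
Reactants: 6 1-bromoundecane
Product: 7 undecylmagnesium bromide (THF solution, titrated before use)
Conditions: Mg turnings, I2 (cat.), THF, rt to 45 °C
Reagents that add atoms: magnesium, [Mg]
Why: Grignard formation by insertion of magnesium into a primary C–Br bond, run dilute with slow addition so that Wurtz coupling stays minor.

Step 5
Reactants: 8 vinylboronic acid pinacol ester (4,4,5,5-tetramethyl-2-vinyl-1,3,2-dioxaborolane); 7 undecylmagnesium bromide; 5 1-bromo-2,3,5-trimethoxybenzene
Product: 10 2-[(2R)-1-(2,3,5-trimethoxyphenyl)tridecan-2-yl]-4,4,5,5-tetramethyl-1,3,2-dioxaborolane, via vinylboron ate complex 9 (not isolated)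
Conditions: 8 (slight excess), 7, NaOSO2CF3, THF, 0 °C to rt; then 5, Pd(OAc)2 (2 mol%), ligand L (2.4 mol%), THF, 60 °C
Reagents that add atoms: none
Why: Zerovalent palladium formed from Pd(OAc)2 and L should insert into the C–Br bond of 5, and NaOSO2CF3 removes bromide so that the cationic divalent arylpalladium can bind the electron-rich vinyl group of ate complex 9. Palladium then bonds to the terminal vinyl carbon while the undecyl group shifts from boron to the internal carbon anti to the metal (1,2-metallate shift, forming C2–C3), and reductive elimination from the resulting alkyl(aryl)palladium forms the aryl–C1 bond and returns zerovalent palladium. The closest known reaction type is the palladium-catalysed enantioselective conjunctive cross-coupling of Grignard-derived vinylboron ate complexes with aryl bromides or triflates, applied here to a new substrate pair, and no ring is closed. The new stereocenter at C2 is controlled by the catalyst alone, because the chiral pocket of L decides which enantiotopic face of the boron-bearing vinyl carbon is bound and attacked while all three components are achiral. The step needs chemoselectivity for the metallate shift over direct Suzuki-type transmetallation and over beta-hydride elimination, which the four-coordinate boron, the halide-free cationic palladium and the wide bite angle of L should secure, and undecyl is the only group that can migrate because the pinacol oxygens stay on boron.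

Step 6
Reactants: 10 2-[(2R)-1-(2,3,5-trimethoxyphenyl)tridecan-2-yl]-4,4,5,5-tetramethyl-1,3,2-dioxaborolane
Product: 11 (2R)-1-(2,3,5-trimethoxyphenyl)tridecan-2-ol
Conditions: 3 M aq NaOH, 30% H2O2, THF, 0 °C to rt
Reagents that add atoms: hydrogen peroxide, OO
Why: Alkaline peroxide oxidation of a secondary boronic ester, in which the alkyl group migrates from boron to oxygen with retention so that C2 should stay R, while the trimethoxyarene is inert to the reagent.

Step 7
Reactants: 11 (2R)-1-(2,3,5-trimethoxyphenyl)tridecan-2-ol
Product: 12 (2R)-1-(2,3,5-trimethoxyphenyl)tridecan-2-yl acetate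
Conditions: Ac2O, pyridine, DMAP (cat.), CH2Cl2, rt
Reagents that add atoms: acetic anhydride, CC(=O)OC(C)=O
Why: DMAP-catalysed acylation of an unhindered secondary alcohol with acetic anhydride, which does not touch the C–O bond at the stereocenter.

Step 8
Reactants: 12 (2R)-1-(2,3,5-trimethoxyphenyl)tridecan-2-yl acetate
Product: 13 (2R)-1-(5-methoxy-3,6-dioxocyclohexa-1,4-dien-1-yl)tridecan-2-yl acetate (target)
Conditions: (NH4)2Ce(NO3)6, MeCN/H2O, 0 °C, neutral work-up
Reagents that add atoms: water, O
Why: Oxidative demethylation of a hydroquinone dimethyl ether, in which two one-electron oxidations by tetravalent cerium and addition of water at ring C2 and C5 expel two molecules of methanol and should give the para-quinone, the 1,4-related methoxy pair being cleaved in preference to the vicinal pair as is usual for 1-alkyl-2,3,5-trimethoxybenzenes, with the acetate and the stereocenter untouched.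

**Compound list**
1 | 5-bromovanillin (3-bromo-4-hydroxy-5-methoxybenzaldehyde) | O=Cc1cc(Br)c(O)c(OC)c1 | starting material
2 | 3-bromo-4,5-dimethoxybenzaldehyde | O=Cc1cc(Br)c(OC)c(OC)c1 | intermediate
3 | 3-bromo-4,5-dimethoxyphenyl formate | O=COc1cc(Br)c(OC)c(OC)c1 | intermediate
4 | 3-bromo-4,5-dimethoxyphenol | Oc1cc(Br)c(OC)c(OC)c1 | intermediate
5 | 1-bromo-2,3,5-trimethoxybenzene | COc1cc(OC)c(OC)c(Br)c1 | intermediate
6 | 1-bromoundecane | CCCCCCCCCCCBr | starting material
7 | undecylmagnesium bromide | CCCCCCCCCCC[Mg]Br | intermediate
8 | vinylboronic acid pinacol ester (4,4,5,5-tetramethyl-2-vinyl-1,3,2-dioxaborolane) | C=CB1OC(C)(C)C(C)(C)O1 | starting material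
9 | bromomagnesium 4,4,5,5-tetramethyl-2-undecyl-2-vinyl-1,3,2-dioxaborolan-2-uide (vinylboron ate complex) | CCCCCCCCCCC[B-]1(C=C)OC(C)(C)C(C)(C)O1.[Mg+]Br | intermediate
10 | 2-[(2R)-1-(2,3,5-trimethoxyphenyl)tridecan-2-yl]-4,4,5,5-tetramethyl-1,3,2-dioxaborolane | CCCCCCCCCCC[C@H](Cc1cc(OC)cc(OC)c1OC)B1OC(C)(C)C(C)(C)O1 | intermediate
11 | (2R)-1-(2,3,5-trimethoxyphenyl)tridecan-2-ol | CCCCCCCCCCC[C@H](Cc1cc(OC)cc(OC)c1OC)O | intermediate
12 | (2R)-1-(2,3,5-trimethoxyphenyl)tridecan-2-yl acetate | CCCCCCCCCCC[C@H](Cc1cc(OC)cc(OC)c1OC)OC(C)=O | intermediate
13 | (2R)-1-(5-methoxy-3,6-dioxocyclohexa-1,4-dien-1-yl)tridecan-2-yl acetate | CCCCCCCCCCC[C@H](CC1=CC(=O)C=C(OC)C1=O)OC(C)=O | target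

Total step count: 8
Longest linear sequence: 7 steps (steps 1, 2, 3, 5, 6, 7, 8)

**Steps most likely to fail**

Step 5. Oxidative addition to the electron-rich bromide may be slow, and its ortho methoxy group may occupy the site on cationic palladium that the vinyl group needs. Direct Suzuki-type transfer, protodeboronation of the ate complex or poor enantiofacial control could then take over. The fallback sets out from 5 and takes the stereocenter from a reagent instead of the catalyst. Bromine–lithium exchange (n-BuLi, THF, −78 °C) should give (2,3,5-trimethoxyphenyl)lithium F1. With BF3·OEt2 at −78 °C this opens commercially available (2R)-2-undecyloxirane F2 at its terminal carbon, so the oxygen-bearing stereocenter is not touched. The product is alcohol 11, where the route is rejoined.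

Step 8. Over-oxidation, competing cleavage of the vicinal methoxy pair to an ortho-quinone, oxidative biaryl coupling, or loss of acetic acid from the product on basic work-up may lower the return. The fallback sets out from phenol 4 and changes the masking of the quinone so that only one oxidation mode is open. Benzylation (BnBr, K2CO3, DMF) should give 5-(benzyloxy)-1-bromo-2,3-dimethoxybenzene F3. Coupling with ate complex 9 under the conditions of step 5 gives 2-[(2R)-1-[5-(benzyloxy)-2,3-dimethoxyphenyl]tridecan-2-yl]-4,4,5,5-tetramethyl-1,3,2-dioxaborolane F4. Oxidation with NaOH and H2O2 gives (2R)-1-[5-(benzyloxy)-2,3-dimethoxyphenyl]tridecan-2-ol F5, and acetylation gives (2R)-1-[5-(benzyloxy)-2,3-dimethoxyphenyl]tridecan-2-yl acetate F6. Hydrogenolysis (H2, Pd on carbon, EtOAc) frees (2R)-1-(5-hydroxy-2,3-dimethoxyphenyl)tridecan-2-yl acetate F7. PhI(OAc)2 in aqueous MeCN at 0 °C then oxidises this para-methoxyphenol at the one carbon para to the hydroxyl, with loss of methanol, and the route is rejoined at 13.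

Step 2. Hydride instead of aryl migration would give the benzoic acid, and excess peracid may attack the electron-rich ring. The fallback sets out from 1 and replaces the methylation, Baeyer-Villiger and methylation sequence by a Dakin oxidation. With 30% H2O2 and aq NaOH at 0 °C to rt under N2, 1 should pass through 3-bromo-4-hydroxy-5-methoxyphenyl formate F8, which is hydrolysed in the same flask to 2-bromo-6-methoxybenzene-1,4-diol F9. Double O-methylation (Me2SO4, K2CO3, acetone, reflux, N2) then gives 5, where the route is rejoined. This shorter path is kept in reserve because the bromohydroquinone is sensitive to air in base.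

**Further compounds**
F1 | step 5 | (2,3,5-trimethoxyphenyl)lithium | [Li]c1cc(OC)cc(OC)c1OC
F2 | step 5 | (2R)-2-undecyloxirane | CCCCCCCCCCC[C@@H]1CO1
F3 | step 8 | 5-(benzyloxy)-1-bromo-2,3-dimethoxybenzene | COc1cc(OCc2ccccc2)cc(Br)c1OC
F4 | step 8 | 2-[(2R)-1-[5-(benzyloxy)-2,3-dimethoxyphenyl]tridecan-2-yl]-4,4,5,5-tetramethyl-1,3,2-dioxaborolane | CCCCCCCCCCC[C@H](Cc1cc(OCc2ccccc2)cc(OC)c1OC)B1OC(C)(C)C(C)(C)O1
F5 | step 8 | (2R)-1-[5-(benzyloxy)-2,3-dimethoxyphenyl]tridecan-2-ol | CCCCCCCCCCC[C@H](Cc1cc(OCc2ccccc2)cc(OC)c1OC)O
F6 | step 8 | (2R)-1-[5-(benzyloxy)-2,3-dimethoxyphenyl]tridecan-2-yl acetate | CCCCCCCCCCC[C@H](Cc1cc(OCc2ccccc2)cc(OC)c1OC)OC(C)=O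
F7 | step 8 | (2R)-1-(5-hydroxy-2,3-dimethoxyphenyl)tridecan-2-yl acetate | CCCCCCCCCCC[C@H](Cc1cc(O)cc(OC)c1OC)OC(C)=O
F8 | step 2 | 3-bromo-4-hydroxy-5-methoxyphenyl formate | O=COc1cc(Br)c(O)c(OC)c1
F9 | step 2 | 2-bromo-6-methoxybenzene-1,4-diol | COc1cc(O)cc(Br)c1O
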